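**Strategy.** The benzene ring is assembled, not functionalized. It is disconnected at C1–C2, C3–C4 and C4–C5 into ethoxyacetylene (C2, C3) and an ester-bearing vinylketene (C4, C1, C6, C5) released by photochemical Wolff rearrangement. The feature exploited is the meta O/H/O array at ring carbons C2–C4: the ynol ether oxygen becomes the C2 ether and the ketene carbonyl the free C4 phenol, so both oxygens arrive differentiated in one operation, with the C1 carboxyl and the C6 side chain already in place. The precursor is an acyclic methyl 2-diazo-3-oxopentanoate carrying a 4-methylidene group and, at C5, the dioxolane-masked ketone with its undecyl chain.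

Key step: step 7

Remark: ring numbering is C1 (carboxyl), C2 (hydroxyl), C4 (methoxy), C6 (2-oxotridecyl). The target has no stereocentre; the carbinol carbon of 3 and the quaternary carbon of transient 12 are formed racemic and are erased in steps 2 and 7.

Step 1
Reactants: 1 dodecanal; 2 methyl 2-(bromomethyl)prop-2-enoate
Product: 3 methyl 4-hydroxy-2-methylidenepentadecanoate (racemic)
Conditions: Zn dust, THF/sat. aq. NH4Cl, 0 °C to rt
Reagents that add atoms: none
Why: Barbier allylation, in which the allylzinc bromide formed in situ from 2 adds to the aldehyde and the hydroxy ester, kept cold and free of acid, should not lactonize; the carbinol centre is formed racemic and is removed in step 2.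

Step 2
Reactants: 3 methyl 4-hydroxy-2-methylidenepentadecanoate
Product: 4 methyl 2-methylidene-4-oxopentadecanoate
Conditions: Dess–Martin periodinane, CH2Cl2, 0 °C to rt
Reagents that add atoms: none
Why: Dess–Martin oxidation of the secondary alcohol runs without base, so the exocyclic double bond should not move into conjugation with the new ketone.

Step 3
Reactants: 4 methyl 2-methylidene-4-oxopentadecanoate
Product: 5 methyl 2-[(2-undecyl-1,3-dioxolan-2-yl)methyl]prop-2-enoate
Conditions: (TMSOCH2)2, TMSOTf (cat.), CH2Cl2, −78 to −20 °C; then pyridine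
Reagents that add atoms: 1,2-bis(trimethylsilyloxy)ethane, C[Si](C)(C)OCCO[Si](C)(C)C
Why: Noyori ketalization is aprotic and cold, the conditions under which β,γ-unsaturated ketones are protected without double-bond shift, and the acrylate is inert to it.

Step 4
Reactants: 5 methyl 2-[(2-undecyl-1,3-dioxolan-2-yl)methyl]prop-2-enoate
Product: 6 2-[(2-undecyl-1,3-dioxolan-2-yl)methyl]prop-2-enoic acid
Conditions: LiOH·H2O, THF/H2O, rt; then cold 1 M HCl to pH 4
Reagents that add atoms: lithium hydroxide, [Li+].[OH-]
Why: Saponification of an unhindered ester; the dioxolane is stable to base and should survive the brief, cold, mildly acidic work-up.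

Step 5
Reactants: 6 2-[(2-undecyl-1,3-dioxolan-2-yl)methyl]prop-2-enoic acid
Product: 8 methyl 4-methylidene-3-oxo-5-(2-undecyl-1,3-dioxolan-2-yl)pentanoate, via acyl imidazolide 7 (not isolated)
Conditions: CDI, THF, rt; then Mg(O2CCH2CO2Me)2, THF, rt to 40 °C; cold 0.5 M HCl work-up
Reagents that add atoms: magnesium bis(methyl malonate), [Mg+2].[O-]C(=O)CC(=O)OC.[O-]C(=O)CC(=O)OC; 1,1'-carbonyldiimidazole, O=C(n1ccnc1)n1ccnc1 (imidazolyl group of 7 only)
Why: Masamune chain extension, in which the acyl imidazolide C-acylates the magnesium malonate half-ester and decarboxylation gives the β-keto ester, held as its magnesium enolate (no Michael acceptor) until work-up.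

Step 6
Reactants: 8 methyl 4-methylidene-3-oxo-5-(2-undecyl-1,3-dioxolan-2-yl)pentanoate
Product: 9 methyl 2-diazo-4-methylidene-3-oxo-5-(2-undecyl-1,3-dioxolan-2-yl)pentanoate
Conditions: p-ABSA, Et3N, MeCN, 0 °C to rt
Reagents that add atoms: 4-acetamidobenzenesulfonyl azide, CC(=O)Nc1ccc(cc1)S(=O)(=O)N=[N+]=[N-]
Why: Regitz diazo transfer to the doubly activated methylene is fast under mild amine base and leaves ketal, ester and alkene untouched.

Step 7
Reactants: 9 methyl 2-diazo-4-methylidene-3-oxo-5-(2-undecyl-1,3-dioxolan-2-yl)pentanoate; 10 ethoxyacetylene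
Product: 15 methyl 2-ethoxy-4-hydroxy-6-[(2-undecyl-1,3-dioxolan-2-yl)methyl]benzoate, via vinylketene 11 (not isolated), via cyclobutenone 12 (not isolated), via dienylketene 13 (not isolated), via cyclohexadienone 14 (not isolated)
Conditions: hν (300 nm), 10 (4 equiv), degassed ClCH2CH2Cl, rt; then 80 °C
Reagents that add atoms: none
Why: Proposed new method: irradiation should expel N2 with 1,2-shift of the alkenyl group (photochemical Wolff rearrangement) to give the ester-bearing vinylketene 11, whose electrophilic central carbon is attacked by the nucleophilic CH terminus of the ynol ether in a polar (2+2) cycloaddition (C3–C4, then C1–C2) to cyclobutenone 12; reversible 4π electrocyclic opening gives dienylketene 13, 6π electrocyclization (C4–C5) gives dienone 14 and enolization gives phenol 15. The closest known reaction type is the photochemical Wolff variant of the Danheiser benzannulation of α-diazo ketones with alkoxy- and siloxyalkynes, and what is new is the 2-diazo-3-oxo ester, which puts an alkoxycarbonyl group on the ketene carbon. The one ring that persists, the six-membered carbocycle, is closed by thermal disrotatory 6π electrocyclization of the (2Z)-dienylketene, whereas the four-membered ring of 12 is made and opened again. No stereocentre results, since the quaternary carbon of racemic 12 becomes aromatic. The regiochemistry (ether at C2, hydroxyl at C4) follows from the polarization of ethoxyacetylene, reinforced by the electron-poor ketene, and the alkenyl group should migrate in preference to methoxy in the Wolff step. The step needs carbon–carbon closure to beat closure through the ester carbonyl oxygen (pyranone formation from the cycloaddition zwitterion or from 13), which the substrate secures through the low nucleophilicity of an ester oxygen and through the reversible 12/13 manifold (light, then 80 °C) that drains into the aromatic product.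

Step 8
Reactants: 15 methyl 2-ethoxy-4-hydroxy-6-[(2-undecyl-1,3-dioxolan-2-yl)methyl]benzoate
Product: 16 methyl 2-ethoxy-4-methoxy-6-[(2-undecyl-1,3-dioxolan-2-yl)methyl]benzoate
Conditions: MeI, K2CO3, acetone, 40 °C
Reagents that add atoms: iodomethane, CI
Why: Williamson O-methylation of the only free phenol; ester, ketal and ethyl ether are inert to carbonate.

Step 9
Reactants: 16 methyl 2-ethoxy-4-methoxy-6-[(2-undecyl-1,3-dioxolan-2-yl)methyl]benzoate
Product: 17 methyl 2-hydroxy-4-methoxy-6-(2-oxotridecyl)benzoate
Conditions: BCl3, CH2Cl2, −78 to 0 °C; then H2O/THF, rt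
Reagents that add atoms: water, O
Why: Chelation-controlled dealkylation, in which boron held between the ester carbonyl and the ortho ethoxy oxygen lets chloride displace the ethyl group while the unchelated 4-methoxy group stays, and the Lewis acid with aqueous work-up also opens the dioxolane to the ketone.

Step 10
Reactants: 17 methyl 2-hydroxy-4-methoxy-6-(2-oxotridecyl)benzoate
Product: 18 2-hydroxy-4-methoxy-6-(2-oxotridecyl)benzoic acid
Conditions: KOH, EtOH/H2O, 70 °C; then 1 M HCl, 0 °C, to pH 2
Reagents that add atoms: potassium hydroxide, [K+].[OH-]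
Why: Saponification, the standard alkaline hydrolysis for acids of the orsellinic type, gives a dianion that is stable to decarboxylation, and cold acidification should release the keto acid without decarboxylation or cyclodehydration.

**Compound list**

1 | dodecanal | CCCCCCCCCCCC=O | starting material
2 | methyl 2-(bromomethyl)prop-2-enoate | COC(=O)C(=C)CBr | starting material
3 | methyl 4-hydroxy-2-methylidenepentadecanoate (racemic) | CCCCCCCCCCCC(O)CC(=C)C(=O)OC | intermediate
4 | methyl 2-methylidene-4-oxopentadecanoate | CCCCCCCCCCCC(=O)CC(=C)C(=O)OC | intermediate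
5 | methyl 2-[(2-undecyl-1,3-dioxolan-2-yl)methyl]prop-2-enoate | CCCCCCCCCCCC1(CC(=C)C(=O)OC)OCCO1 | intermediate
6 | 2-[(2-undecyl-1,3-dioxolan-2-yl)methyl]prop-2-enoic acid | CCCCCCCCCCCC1(CC(=C)C(=O)O)OCCO1 | intermediate
7 | 1-{2-[(2-undecyl-1,3-dioxolan-2-yl)methyl]prop-2-enoyl}-1H-imidazole (acyl imidazolide, not isolated) | CCCCCCCCCCCC1(CC(=C)C(=O)n2ccnc2)OCCO1 | intermediate
8 | methyl 4-methylidene-3-oxo-5-(2-undecyl-1,3-dioxolan-2-yl)pentanoate | CCCCCCCCCCCC1(CC(=C)C(=O)CC(=O)OC)OCCO1 | intermediate
9 | methyl 2-diazo-4-methylidene-3-oxo-5-(2-undecyl-1,3-dioxolan-2-yl)pentanoate | CCCCCCCCCCCC1(CC(=C)C(=O)C(=[N+]=[N-])C(=O)OC)OCCO1 | intermediate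
10 | ethoxyacetylene (ethoxyethyne) | CCOC#C | starting material
11 | methyl 2-(oxomethylidene)-3-[(2-undecyl-1,3-dioxolan-2-yl)methyl]but-3-enoate (vinylketene, not isolated) | CCCCCCCCCCCC1(CC(=C)C(=C=O)C(=O)OC)OCCO1 | intermediate
12 | methyl 2-ethoxy-4-oxo-1-[3-(2-undecyl-1,3-dioxolan-2-yl)prop-1-en-2-yl]cyclobut-2-ene-1-carboxylate (racemic cyclobutenone, not isolated) | CCCCCCCCCCCC1(CC(=C)C2(C(=O)OC)C(=O)C=C2OCC)OCCO1 | intermediate
13 | methyl (2Z)-3-ethoxy-5-oxo-2-[3-(2-undecyl-1,3-dioxolan-2-yl)prop-1-en-2-yl]penta-2,4-dienoate (dienylketene, not isolated) | CCCCCCCCCCCC1(CC(=C)/C(C(=O)OC)=C(/OCC)C=C=O)OCCO1 | intermediate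
14 | methyl 6-ethoxy-4-oxo-2-[(2-undecyl-1,3-dioxolan-2-yl)methyl]cyclohexa-1,5-diene-1-carboxylate (cyclohexadienone, not isolated) | CCCCCCCCCCCC1(CC2=C(C(=O)OC)C(OCC)=CC(=O)C2)OCCO1 | intermediate
15 | methyl 2-ethoxy-4-hydroxy-6-[(2-undecyl-1,3-dioxolan-2-yl)methyl]benzoate | CCCCCCCCCCCC1(Cc2cc(O)cc(OCC)c2C(=O)OC)OCCO1 | intermediate
16 | methyl 2-ethoxy-4-methoxy-6-[(2-undecyl-1,3-dioxolan-2-yl)methyl]benzoate | CCCCCCCCCCCC1(Cc2cc(OC)cc(OCC)c2C(=O)OC)OCCO1 | intermediate
17 | methyl 2-hydroxy-4-methoxy-6-(2-oxotridecyl)benzoate | CCCCCCCCCCCC(=O)Cc1cc(OC)cc(O)c1C(=O)OC | intermediate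
18 | 2-hydroxy-4-methoxy-6-(2-oxotridecyl)benzoic acid | CCCCCCCCCCCC(=O)Cc1cc(OC)cc(O)c1C(=O)O | target

**Step count.** Total: 10 steps. Longest linear sequence: 10 steps (1 to 18).

**Steps most likely to fail**

1. Step 7 (bears the label). What may go wrong: ring closure through the ester oxygen in place of carbon, either in the cycloaddition zwitterion or in the dienylketene; competing migration in the Wolff step; and acylation of the product phenol by unreacted ketene. Fallback with known chemistry, which abandons ring construction and starts again from dodecanal 1: the benzylic anion of methyl 2,4-dimethoxy-6-methylbenzoate (LDA, THF, −78 °C, lateral lithiation) is added to 1 and quenched cold with acetic acid before the alkoxide can lactonize, which should give methyl 2-(2-hydroxytridecyl)-4,6-dimethoxybenzoate F1 (racemic). Dess–Martin oxidation should give methyl 2,4-dimethoxy-6-(2-oxotridecyl)benzoate F2. BCl3 (CH2Cl2, −78 to 0 °C) then removes only the methyl ether chelated to the ester, and the route is rejoined at 17, one step before the target.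

2. Step 5. What may go wrong: conjugate addition of liberated imidazole to the acryloyl imidazolide, or self-condensation of the vinyl ketone once its magnesium enolate is protonated. Fallback from ketal ester 5, which reaches the diazo compound without a free β-keto ester: DIBAL-H (CH2Cl2, −78 °C) should reduce 5 to 2-[(2-undecyl-1,3-dioxolan-2-yl)methyl]prop-2-en-1-ol F3. MnO2 (CH2Cl2, rt) should give 2-[(2-undecyl-1,3-dioxolan-2-yl)methyl]prop-2-enal F4. DBU-catalysed aldol-type addition of methyl diazoacetate (MeCN, rt) should give methyl 2-diazo-3-hydroxy-4-methylidene-5-(2-undecyl-1,3-dioxolan-2-yl)pentanoate F5 (racemic). Oxidation of the carbinol with IBX in DMSO rejoins the route at 9.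

3. Step 3. What may go wrong: migration of the exocyclic double bond of 4 into conjugation with the ketone, under the Lewis acid or already during isolation of 4. Fallback from dodecanal 1, which never exposes an enolizable ketone beside the acrylate: propane-1,3-dithiol and BF3·OEt2 (CH2Cl2) should give 2-undecyl-1,3-dithiane F6. Lithiation (n-BuLi, THF, −30 °C) and addition to excess 2 at −78 °C should give methyl 2-[(2-undecyl-1,3-dithian-2-yl)methyl]prop-2-enoate F7; direct and allylic displacement of bromide lead to the same compound. Oxidative transketalization with PhI(O2CCF3)2 and ethylene glycol in MeCN rejoins the route at 5.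

**Further compounds**

F1 | step 7 | methyl 2-(2-hydroxytridecyl)-4,6-dimethoxybenzoate (racemic) | CCCCCCCCCCCC(O)Cc1cc(OC)cc(OC)c1C(=O)OC
F2 | step 7 | methyl 2,4-dimethoxy-6-(2-oxotridecyl)benzoate | CCCCCCCCCCCC(=O)Cc1cc(OC)cc(OC)c1C(=O)OC
F3 | step 5 | 2-[(2-undecyl-1,3-dioxolan-2-yl)methyl]prop-2-en-1-ol | CCCCCCCCCCCC1(CC(=C)CO)OCCO1
F4 | step 5 | 2-[(2-undecyl-1,3-dioxolan-2-yl)methyl]prop-2-enal | CCCCCCCCCCCC1(CC(=C)C=O)OCCO1
F5 | step 5 | methyl 2-diazo-3-hydroxy-4-methylidene-5-(2-undecyl-1,3-dioxolan-2-yl)pentanoate (racemic) | CCCCCCCCCCCC1(CC(=C)C(O)C(=[N+]=[N-])C(=O)OC)OCCO1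
F6 | step 3 | 2-undecyl-1,3-dithiane | CCCCCCCCCCCC1SCCCS1
F7 | step 3 | methyl 2-[(2-undecyl-1,3-dithian-2-yl)methyl]prop-2-enoate | CCCCCCCCCCCC1(CC(=C)C(=O)OC)SCCCS1
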